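Numbering (germacrane): C1 enol-ether carbon of the dihydrofuran, C2 its CH=, C3 CH2, C4 the O/CH3 quaternary carbon, C5 exocyclic CH=, C6/C7/C11/C12 the γ/β/α/C=O carbons of the butenolide, C8 CHOAc, C9 CH2, C10 C(OH)CH3, C13 CH2OAc.
Enabling feature: the chain O–C1=C2–C3–C4–C5=C6, shared by the dihydrofuran, the ten-membered carbocycle and the alkylidene butenolide, is an oxy-Cope retron whose oxygen lies 1,4 to C4.
Cuts: O–C4 first (C1 ketone + C4=C5=C6 allene). Then C3–C4 is cut while C1–C6 is rejoined as a temporary bond, which gives a cyclohexane fused to the butenolide with vinyl on C1 and propynyl on C6. Then C6–propynyl, C1–vinyl, C10–O, C1=O and the furan bonds (Feist–Bénary).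
Forward: furan/cyclohexane bicycle (step 1), butenolide (steps 9–10), then carbocycle, dihydrofuran and nine-membered oxacycle together (step 11), then the acetates.
Stereochemistry: C8 comes from asymmetric transfer hydrogenation. C10, C1 and C6 are set by attack anti to C8–OTBS. C6 is consumed, and its chirality passes through the allene axis to C4 and to the E geometry of C5=C6.

Key step: step 11

Remark: 4–8 are carried as mixtures of C10 epimers, because C10 is planarised in step 6. The peroxide and hemiketal centres of 13 and 14 are left undefined, because C6 is reset in step 10.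

Step 1
Reactants: 1 5-methylcyclohexane-1,3-dione; 2 ethyl bromopyruvate
Product: 4 ethyl 6-methyl-4-oxo-4,5,6,7-tetrahydro-1-benzofuran-3-carboxylate, via hydroxydihydrofuran 3 (not isolated)
Conditions: K2CO3, MeCN, 0 °C to rt; then TsOH·H2O (cat.), PhMe, reflux, Dean–Stark
Reagents that add atoms: none
Why: Feist–Bénary furan synthesis, in which C2 of the symmetric dione adds to the ketone of 2, the enol oxygen displaces bromide and acid dehydrates 3, so that the ester (future C13) sits on C11, C12 stays a free α-CH and the ketone stays at C8.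

Step 2
Reactants: 4 furan keto ester
Product: 5 ethyl (8S)-4-hydroxy-6-methyl-4,5,6,7-tetrahydro-1-benzofuran-3-carboxylate
Conditions: RuCl[(S,S)-TsDPEN](p-cymene) (1 mol %), HCO2H–Et3N (5:2), 40 °C
Reagents that add atoms: none
Why: Noyori asymmetric transfer hydrogenation of a hetaryl alkyl ketone of the 1-tetralone type, in which the catalyst alone should fix C8 as S in both C10 epimers.

Step 3
Reactants: 5 hydroxy ester
Product: 6 (8S)-3-(hydroxymethyl)-6-methyl-4,5,6,7-tetrahydro-1-benzofuran-4-ol
Conditions: LiAlH4, THF, 0 °C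
Reagents that add atoms: none
Why: Standard hydride reduction of the furan-3-carboxylate to the primary alcohol C13, which leaves C8 untouched (any lactone between C8–OH and the ester is reduced to the same diol).

Step 4
Reactants: 6 diol
Product: 7 bis(tert-butyldimethylsilyl) ether of 6
Conditions: TBSCl, imidazole, DMF, rt
Reagents that add atoms: tert-butyldimethylsilyl chloride CC(C)(C)[Si](C)(C)Cl
Why: Routine silylation of a primary and a secondary alcohol, which also makes C8–O the bulky pseudo-axial group (peri strain against C13) that steers steps 6, 7 and 10.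

Step 5
Reactants: 7 bis-TBS furan
Product: 8 (8S)-4-(TBSO)-3-(TBSOCH2)-6-methyl-5,6-dihydro-1-benzofuran-7(4H)-one
Conditions: DDQ (2.2 equiv), THF–H2O (9:1), 0 °C
Reagents that add atoms: water O
Why: Hetero-benzylic oxidation with DDQ, where hydride abstraction should be fastest at C1 (the only CH2 on an α-carbon of the furan), water captures the furfuryl cation and a second equivalent of DDQ gives the deactivated 2-acylfuran.

Step 6
Reactants: 8 furyl ketone
Product: 10 (8S,10S)-α-hydroxy ketone, via potassium enolate 9 (not isolated)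
Conditions: KN(SiMe3)2, THF, −78 °C; then 2-(phenylsulfonyl)-3-phenyloxaziridine, −78 °C; aq NH4Cl
Reagents that add atoms: 2-(phenylsulfonyl)-3-phenyloxaziridine O=S(=O)(N1OC1c1ccccc1)c1ccccc1
Why: Davis enolate hydroxylation at the only enolisable position, in which both C10 epimers converge on 9 and the oxidant should approach anti to the pseudo-axial C8–OTBS, placing C10–OH trans to C8–O.

Step 7
Reactants: 10 α-hydroxy ketone
Product: 11 (1R,8S,10S)-7-ethenyl 6,7-diol
Conditions: CH2=CHMgBr (3.5 equiv), THF, −78 to 0 °C; aq NH4Cl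
Reagents that add atoms: vinylmagnesium bromide C=C[Mg]Br
Why: Cram-chelate Grignard 1,2-addition, in which the magnesium alkoxide of C10–OH holds C10–O in the carbonyl plane and C10–CH3 axial, so that vinyl should enter from the face opposite to C10–CH3 and C8–OTBS (vinyl cis to C10–O, C1–O cis to C8–O).

Step 8
Reactants: 11 diol
Product: 12 bis(triethylsilyl) ether of 11
Conditions: TESOTf, 2,6-lutidine, CH2Cl2, −78 to 0 °C
Reagents that add atoms: triethylsilyl triflate CC[Si](CC)(CC)OS(=O)(=O)C(F)(F)F
Why: Silyl triflate silylation of two tertiary alcohols under buffered conditions, which blocks the Achmatowicz pathway in step 9, the retro-aldol and retro-ene pathways in step 11 and the nucleophilicity of C10–O.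

Step 9
Reactants: 12 tetrasilylated furan
Product: 14 γ-hydroxybutenolide (C6 hemiketal), via furan endoperoxide 13 (not isolated)
Conditions: O2, tetraphenylporphyrin (cat.), hv, iPr2NEt, CH2Cl2, −78 °C to rt
Reagents that add atoms: dioxygen O=O
Why: Furan photooxygenation ([4+2] with singlet oxygen) followed by Kornblum–DeLaMare fragmentation, in which only C12 carries a hydrogen, so C12 becomes the lactone carbonyl and C6 the hemiketal carbon, while the isolated vinyl group is inert.

Step 10
Reactants: 14 γ-hydroxybutenolide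
Product: 16 (1S,6S,8S,10S)-7a-(prop-1-ynyl)-7-vinyl bicyclic butenolide (vinyl cis to propynyl), via hydroxy acid 15 (not isolated)
Conditions: MeC≡CMgBr (4 equiv), LaCl3·2LiCl (30 mol %), THF, −78 to 0 °C; pH 5 citrate buffer
Reagents that add atoms: prop-1-ynylmagnesium bromide CC#C[Mg]Br
Why: Grignard addition to the ring-opened keto carboxylate of a pseudo-acid with spontaneous lactonisation of the Z hydroxy acid, in which the slim alkynyl nucleophile should attack C6 from the face opposite to the syn-axial C8–OTBS and C10–CH3 groups, leaving the lactone oxygen cis to C8–O.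

Step 11
Reactants: 16 Cope substrate
Product: 19 (4S,8S,10S)-1,4-epoxygermacratrienolide silyl ether, via silyl enol ether allene 17 (not isolated), via allenyl ketone 18 (not isolated)
Conditions: PhMe (0.01 M), BHT (cat.), sealed tube, 160 °C; cool to 0 °C, then iPrOH (1.1 equiv), Ph3PAuNTf2 (5 mol %), 0 °C to rt
Reagents that add atoms: none
Why: Proposed new method: heating brings the equatorial C1 vinyl and the axial C6 propynyl group into contact for a suprafacial [3,3] silyloxy-Cope shift that forms C3–C4, breaks the acyloxy-substituted, allylic and propargylic C1–C6 bond between two fully substituted carbons and expands the cyclohexane to the ten-membered carbocycle 17, the closest known types being the thermal silyloxy-Cope rearrangement of aldol-type 1,5-dienes and the acetylenic oxy-Cope rearrangement to allenyl carbonyl compounds. iPrOH then cleaves the labile silyl enol ether to ketone 18, monovalent gold binds the alkyl-substituted, more electron-rich C4=C5 bond, the C1 carbonyl oxygen attacks C4 anti to gold, loss of H-2 gives the enol ether and protodeauration at C5 releases the catalyst, the closest known types being gold-catalysed exo-hydroalkoxylation of γ-hydroxyallenes and carbonyl-oxygen cyclisation of 4-alkynyl ketones. Ring closures: the carbocycle arises by four-atom ring expansion, the dihydrofuran by 5-exo-trig attack on the proximal allene carbon, and the same O–C4 bond closes the nine-membered oxacycle transannularly. The only new stereocentre, C4, is set by chirality transfer, since C6 fixes the allene axis in the suprafacial shift and anti attack from the C7 side, the only side that the C8–C10 bridge lets the carbonyl reach, turns the axis into 4S and into the E geometry (C4 cis to C7) of C5=C6. The selectivities needed are the Cope partner (the equatorial vinyl is antiperiplanar to C6–C7 and cannot reach C11), O- over C-attack (C2 could close only three- or four-membered rings) and C1=O over C10–O (silenced as the hindered TES ether). No base is present, so retro-aldol cleavage of the vinylogous aldol bond C1–C6 and the loss of the C6 configuration that an alkoxide would invite are avoided.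

Step 12
Reactants: 19 trisilyl ether
Product: 20 (4S,8S,10S)-8,10,13-triol
Conditions: Bu4NF–AcOH (1:1), THF, 0 °C to rt
Reagents that add atoms: none
Why: Buffered fluoride desilylation, whose near-neutral medium should spare the acid-labile enol ether and the base-labile enol lactone while cleaving two TBS ethers and the tertiary TES ether.

Step 13
Reactants: 20 triol
Product: 21 CNP0144020.1
Conditions: Ac2O, pyridine, DMAP (cat.), CH2Cl2, 0 °C
Reagents that add atoms: acetic anhydride CC(=O)OC(C)=O
Why: Selective acetylation, in which the primary C13 and secondary C8 alcohols are acylated and the hindered tertiary C10 alcohol should remain free.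

Compound list
1 | 5-methylcyclohexane-1,3-dione | CC1CC(=O)CC(=O)C1 | starting material
2 | ethyl bromopyruvate | CCOC(=O)C(=O)CBr | starting material
3 | ethyl 3-hydroxy-6-methyl-4-oxo-2,3,4,5,6,7-hexahydro-1-benzofuran-3-carboxylate | CCOC(=O)C1(O)COC2=C1C(=O)CC(C)C2 | intermediate
4 | ethyl 6-methyl-4-oxo-4,5,6,7-tetrahydro-1-benzofuran-3-carboxylate | CCOC(=O)c1coc2CC(C)CC(=O)c12 | intermediate
5 | (8S)-hydroxy ester, both C10 epimers | CCOC(=O)c1coc2CC(C)C[C@H](O)c12 | intermediate
6 | (8S)-diol, both C10 epimers | OCc1coc2CC(C)C[C@H](O)c12 | intermediate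
7 | (8S)-bis-TBS ether | CC(C)(C)[Si](C)(C)OCc1coc2CC(C)C[C@H](O[Si](C)(C)C(C)(C)C)c12 | intermediate
8 | (8S)-C1 furyl ketone | CC(C)(C)[Si](C)(C)OCc1coc2C(=O)C(C)C[C@H](O[Si](C)(C)C(C)(C)C)c12 | intermediate
9 | potassium C1,C10-enolate of 8 | CC(C)(C)[Si](C)(C)OCc1coc2C([O-])=C(C)C[C@H](O[Si](C)(C)C(C)(C)C)c12.[K+] | intermediate
10 | (8S,10S)-10-hydroxy ketone, C10–OH trans to C8–O | CC(C)(C)[Si](C)(C)OCc1coc2C(=O)[C@@](C)(O)C[C@H](O[Si](C)(C)C(C)(C)C)c12 | intermediate
11 | (1R,8S,10S)-1-vinyl 1,10-diol, C1–OH cis to C8–O | CC(C)(C)[Si](C)(C)OCc1coc2[C@@](O)(C=C)[C@@](C)(O)C[C@H](O[Si](C)(C)C(C)(C)C)c12 | intermediate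
12 | 1,10-bis-TES ether of 11 | CC(C)(C)[Si](C)(C)OCc1coc2[C@@](O[Si](CC)(CC)CC)(C=C)[C@@](C)(O[Si](CC)(CC)CC)C[C@H](O[Si](C)(C)C(C)(C)C)c12 | intermediate
13 | C6,C12-endoperoxide of 12 | CC(C)(C)[Si](C)(C)OCC1=C2[C@@H](O[Si](C)(C)C(C)(C)C)C[C@](C)(O[Si](CC)(CC)CC)[C@](O[Si](CC)(CC)CC)(C=C)C23OOC1O3 | intermediate
14 | γ-hydroxybutenolide (C6 hemiketal; C1, C8, C10 unchanged) | CC(C)(C)[Si](C)(C)OCC1=C2[C@@H](O[Si](C)(C)C(C)(C)C)C[C@](C)(O[Si](CC)(CC)CC)[C@](O[Si](CC)(CC)CC)(C=C)C2(O)OC1=O | intermediate
15 | (Z)-γ-hydroxy acid, C6 carbinol bearing propynyl | CC(C)(C)[Si](C)(C)OC/C(C(=O)O)=C1\[C@@H](O[Si](C)(C)C(C)(C)C)C[C@](C)(O[Si](CC)(CC)CC)[C@](O[Si](CC)(CC)CC)(C=C)[C@]1(O)C#CC | intermediate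
16 | (1S,6S,8S,10S)-Cope substrate; lactone O, C1–O and C8–O on one face, propynyl, vinyl and C10–O on the other | CC(C)(C)[Si](C)(C)OCC1=C2[C@@H](O[Si](C)(C)C(C)(C)C)C[C@](C)(O[Si](CC)(CC)CC)[C@](O[Si](CC)(CC)CC)(C=C)[C@@]2(C#CC)OC1=O | intermediate
17 | ten-membered silyl enol ether allene (C10 cis to C3 on C1=C2; seen from C4 toward C6 with C3 up, the lactone O lies left) | CC(C)(C)[Si](C)(C)OCC1=C2[C@@H](O[Si](C)(C)C(C)(C)C)C[C@](C)(O[Si](CC)(CC)CC)/C(O[Si](CC)(CC)CC)=C\CC(C)=[C@]=C2OC1=O | intermediate
18 | ten-membered allenyl ketone, same axis | CC(C)(C)[Si](C)(C)OCC1=C2[C@@H](O[Si](C)(C)C(C)(C)C)C[C@](C)(O[Si](CC)(CC)CC)C(=O)CCC(C)=[C@]=C2OC1=O | intermediate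
19 | (4S,8S,10S)-8,13-bis(TBSO)-10-(TESO)-1,4-epoxygermacra-1,5E,7(11)-trien-12,6-olide | CC(C)(C)[Si](C)(C)OCC1=C2/C(=C\[C@]3(C)CC=C(O3)[C@@](C)(O[Si](CC)(CC)CC)C[C@@H]2O[Si](C)(C)C(C)(C)C)OC1=O | intermediate
20 | (4S,8S,10S)-8,10,13-trihydroxy-1,4-epoxygermacra-1,5E,7(11)-trien-12,6-olide | OCC1=C2/C(=C\[C@]3(C)CC=C(O3)[C@@](C)(O)C[C@@H]2O)OC1=O | intermediate
21 | (4S,8S,10S)-8,13-diacetoxy-10-hydroxy-1,4-epoxygermacra-1,5E,7(11)-trien-12,6-olide (CNP0144020.1) | CC(=O)OCC1=C2/C(=C\[C@]3(C)CC=C(O3)[C@@](C)(O)C[C@@H]2OC(C)=O)OC1=O | target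

Total step count: 13. Longest linear sequence: 13.

Steps most likely to fail

Step 11. The sigmatropic equilibrium may stop short of the ten-membered ring. The allene axis may racemise on gold through a planar allyl cation. Early loss of the C10 silyl group would let the tertiary alcohol compete for C4. The fallback sets out from 16 and returns at 19 by known reaction types taken one at a time. The thermolysis is run alone and the crude 17 is hydrolysed with AcOH–THF–H2O at 0 °C, so that the allenyl ketone 18 is isolated. Ph3PAuCl/AgOTf (cat.) in MeOH–CH2Cl2 then lets the hemiketal hydroxyl of 18 add to C4. This is an alcohol-type nucleophile of the kind established for gold-catalysed exo-hydroalkoxylation of hydroxyallenes with axis-to-centre transfer, and it gives the cyclic methyl ketal F1. TMSOTf/iPr2NEt eliminates methanol from F1 toward C2 (C10 is quaternary) and gives 19.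

Step 10. Addition to the crowded C6 carbonyl may be slow. The neighbouring C1 silyl group may migrate to the new alkoxide. Facial selectivity may be poor. The fallback sets out from 14 and returns at 16 by replacing carbonyl addition with substitution at an oxocarbenium ion. Ac2O/DMAP/Et3N gives the γ-acetoxybutenolide F2. BF3·OEt2 at −78 °C ionises it, and tributyl(prop-1-ynyl)stannane captures C6 from the same open face.

Step 5. The furfuryl cation may be captured at the free ring position C12, the ring may be over-oxidised, or silyl ethers may be lost. The fallback sets out from 7 and returns at 8 by replacing hydride abstraction with deprotonation. nBuLi then TMSCl blocks C12 and gives the 2-silylfuran F3. sBuLi/TMEDA lithiates C1 laterally, and B(OMe)3 followed by H2O2/NaOH gives the furfuryl alcohol F4. MnO2 gives the silylated ketone F5. K2CO3/MeOH removes the silyl group, which is now activated by the acyl group, and gives 8.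

Further compounds
F1 | step 11 | C1 methyl ketal of the 1,4-epoxide (tetrahydrofuran, C1 epimers) | CC(C)(C)[Si](C)(C)OCC1=C2/C(=C\[C@]3(C)CCC(OC)(O3)[C@@](C)(O[Si](CC)(CC)CC)C[C@@H]2O[Si](C)(C)C(C)(C)C)OC1=O
F2 | step 10 | γ-acetoxybutenolide from 14 | CC(C)(C)[Si](C)(C)OCC1=C2[C@@H](O[Si](C)(C)C(C)(C)C)C[C@](C)(O[Si](CC)(CC)CC)[C@](O[Si](CC)(CC)CC)(C=C)C2(OC(C)=O)OC1=O
F3 | step 5 | C12-trimethylsilyl derivative of 7 | CC(C)(C)[Si](C)(C)OCc1c([Si](C)(C)C)oc2CC(C)C[C@H](O[Si](C)(C)C(C)(C)C)c12
F4 | step 5 | C1 alcohol of F3 | CC(C)(C)[Si](C)(C)OCc1c([Si](C)(C)C)oc2C(O)C(C)C[C@H](O[Si](C)(C)C(C)(C)C)c12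
F5 | step 5 | C12-trimethylsilyl derivative of 8 | CC(C)(C)[Si](C)(C)OCc1c([Si](C)(C)C)oc2C(=O)C(C)C[C@H](O[Si](C)(C)C(C)(C)C)c12
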